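**Retrosynthetic overview**
1. The target ⇐ its bis-acetonide. The pyran ring is closed last, by oxa-6π electrocyclisation of a 1-oxatriene (C3=O … C1H–OMe) and loss of MeOH.
2. The oxatriene ⇐ C4–C4a bond, made by addition–elimination of the side-chain methyl ketone enolate on a carbocyclic vinylogous acyl triflate.
3. The carbocycle ⇐ Dieckmann closure (C5–C6) of an acyclic keto ester; it is built before the pyran.
4. The ring diol (C7, C8) and the side-chain diol (C2', C3') are the same syn C(Me)(OH)–CH(OH) unit, so both come from C-methylated D-tartrate acetonide; C6' comes from (S)-1-bromo-2-methylbutane.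
5. Ring order: carbocycle (step 6), then pyran (step 11).

Assumption: core atoms carry isochromene numbers (C1–C8a) and side-chain atoms primed numbers; the enolate methylation of tartrate acetonide is taken to go with net retention (trans-diester kept), as I recall it for this enolate — the route depends on this and it should be checked first.

**Route**

Step 1
Reactants: 1 dimethyl (4S,5S)-2,2-dimethyl-1,3-dioxolane-4,5-dicarboxylate (dimethyl 2,3-O-isopropylidene-D-tartrate)
Product: 3 dimethyl (4S,5S)-2,2,4-trimethyl-1,3-dioxolane-4,5-dicarboxylate, via lithium ester enolate 2 (not isolated)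
Conditions: LiN(i-Pr)2, THF/DMPU, −78 °C; MeI, −78 °C
Reagents that add atoms: iodomethane CI
Why: Seebach alkylation of the tartrate acetonide enolate, in which the remaining stereocentre (bought with D-tartaric acid) directs MeI so that methyl replaces H with net retention and the trans-diester with the new (S) quaternary centre results.

Step 2
Reactants: 3 dimethyl (4S,5S)-2,2,4-trimethyl-1,3-dioxolane-4,5-dicarboxylate
Product: 4 methyl (4S,5S)-5-[methoxy(methyl)carbamoyl]-2,2,4-trimethyl-1,3-dioxolane-4-carboxylate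
Conditions: MeNH(OMe)·HCl, i-PrMgCl, THF, −20 °C
Reagents that add atoms: N,O-dimethylhydroxylamine hydrochloride CNOC.Cl
Why: Weinreb aminolysis with the magnesium amide converts only the ester on the CH carbon, because the ester on the quaternary carbon is far more hindered; no stereocentre is touched.

Step 3
Reactants: 4 methyl (4S,5S)-5-[methoxy(methyl)carbamoyl]-2,2,4-trimethyl-1,3-dioxolane-4-carboxylate
Product: 5 methyl (4S,5S)-5-(methoxyacetyl)-2,2,4-trimethyl-1,3-dioxolane-4-carboxylate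
Conditions: Bu3SnCH2OMe, n-BuLi, THF, −78 °C; then 4, −78 °C; aq. NH4Cl
Reagents that add atoms: tributyl(methoxymethyl)stannane CCCC[Sn](CCCC)(CCCC)COC
Why: Weinreb ketone synthesis with methoxymethyllithium (tin–lithium exchange), where the chelated tetrahedral adduct stops at the ketone and the hindered ester is left alone at −78 °C.

Step 4
Reactants: 5 methyl (4S,5S)-5-(methoxyacetyl)-2,2,4-trimethyl-1,3-dioxolane-4-carboxylate
Product: 7 methyl (4S,5S)-5-[(Z)-2-methoxy-1-(trifluoromethylsulfonyloxy)ethenyl]-2,2,4-trimethyl-1,3-dioxolane-4-carboxylate, via lithium Z-enolate 6 (not isolated)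
Conditions: LiN(SiMe3)2, THF, −78 °C; Comins' reagent, −78 → 0 °C
Reagents that add atoms: N-(5-chloropyridin-2-yl)bis(trifluoromethanesulfonimide) FC(F)(F)S(=O)(=O)N(c1ccc(Cl)cn1)S(=O)(=O)C(F)(F)F
Why: Kinetic, chelation-assisted enolisation on the CH2OMe side followed by O-triflation gives the enol triflate; its alkene geometry is lost later and does not matter.

Step 5
Reactants: 7 methyl (4S,5S)-5-[(Z)-2-methoxy-1-(trifluoromethylsulfonyloxy)ethenyl]-2,2,4-trimethyl-1,3-dioxolane-4-carboxylate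
Product: 8 methyl (4S,5R)-5-[(1Z)-1-methoxy-3-oxobut-1-en-2-yl]-2,2,4-trimethyl-1,3-dioxolane-4-carboxylate
Conditions: Pd(PPh3)4 (5 mol %), LiCl, CO (1 atm), Me4Sn, THF, 55 °C
Reagents that add atoms: carbon monoxide [C-]#[O+]; tetramethylstannane C[Sn](C)(C)C
Why: Carbonylative Stille coupling (oxidative addition of zerovalent palladium to the vinyl triflate, CO insertion, methyl transfer from tin) gives the β-methoxy enone that carries C1, C8a, C4a and C5.

Step 6
Reactants: 8 methyl (4S,5R)-5-[(1Z)-1-methoxy-3-oxobut-1-en-2-yl]-2,2,4-trimethyl-1,3-dioxolane-4-carboxylate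
Product: 10 (3aS,7aR,7Z)-7-(methoxymethylidene)-2,2,3a-trimethyl-4-oxo-3a,4,7,7a-tetrahydro-1,3-benzodioxol-6-yl trifluoromethanesulfonate, via potassium dione enolate 9 (not isolated)
Conditions: KN(SiMe3)2, THF, −78 °C → rt; then PhNTf2, 0 °C → rt
Reagents that add atoms: N-phenylbis(trifluoromethanesulfonimide) FC(F)(F)S(=O)(=O)N(c1ccccc1)S(=O)(=O)C(F)(F)F
Why: Dieckmann (intramolecular Claisen) condensation from the only enolisable position closes the carbocycle (C5–C6), and the dione enolate is O-triflated at the less hindered, more electron-rich oxygen on C4a (remote from quaternary C7) to give the vinylogous acyl triflate; C7 and C8 are untouched.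

Step 7
Reactants: 4 methyl (4S,5S)-5-[methoxy(methyl)carbamoyl]-2,2,4-trimethyl-1,3-dioxolane-4-carboxylate; 11 (S)-1-bromo-2-methylbutane
Product: 13 methyl (4S,5S)-2,2,4-trimethyl-5-[(3S)-3-methylpentanoyl]-1,3-dioxolane-4-carboxylate, via Grignard reagent 12 (not isolated)
Conditions: Mg, THF; then 4, THF, −20 → 0 °C; aq. NH4Cl
Reagents that add atoms: none
Why: Weinreb ketone synthesis with the Grignard reagent of the bought (S)-bromide, whose stereocentre is β to magnesium and is not affected.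

Step 8
Reactants: 13 methyl (4S,5S)-2,2,4-trimethyl-5-[(3S)-3-methylpentanoyl]-1,3-dioxolane-4-carboxylate
Product: 15 methyl (4S,5S)-2,2,4-trimethyl-5-[(1Z,3S)-3-methyl-1-(trifluoromethylsulfonyloxy)pent-1-en-1-yl]-1,3-dioxolane-4-carboxylate, via potassium Z-enolate 14 (not isolated)
Conditions: KN(SiMe3)2, THF, −78 °C; Comins' reagent, −78 → 0 °C
Reagents that add atoms: N-(5-chloropyridin-2-yl)bis(trifluoromethanesulfonimide) FC(F)(F)S(=O)(=O)N(c1ccc(Cl)cn1)S(=O)(=O)C(F)(F)F
Why: Kinetic deprotonation of the CH2 group gives the Z(O)-enolate, which is trapped as the (Z)-enol triflate and so fixes the later alkene geometry.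

Step 9
Reactants: 15 methyl (4S,5S)-2,2,4-trimethyl-5-[(1Z,3S)-3-methyl-1-(trifluoromethylsulfonyloxy)pent-1-en-1-yl]-1,3-dioxolane-4-carboxylate
Product: 16 methyl (4S,5R)-2,2,4-trimethyl-5-[(2E,4S)-4-methylhex-2-en-2-yl]-1,3-dioxolane-4-carboxylate
Conditions: Me2CuLi (from MeLi and CuI), THF/Et2O, −20 → 0 °C
Reagents that add atoms: lithium dimethylcuprate [Li+].C[Cu-]C
Why: Cuprate cross-coupling of the vinyl triflate goes with retention, turning the (Z)-triflate into the (E)-trisubstituted alkene, while the hindered ester is inert to the cuprate.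

Step 10
Reactants: 16 methyl (4S,5R)-2,2,4-trimethyl-5-[(2E,4S)-4-methylhex-2-en-2-yl]-1,3-dioxolane-4-carboxylate
Product: 18 1-[(4S,5R)-2,2,4-trimethyl-5-[(2E,4S)-4-methylhex-2-en-2-yl]-1,3-dioxolan-4-yl]ethanone, via lithium silyl enolate 17 (not isolated)
Conditions: Me3SiCH2Li (2.5 equiv), pentane/THF, 0 °C → rt; then MeOH, rt
Reagents that add atoms: (trimethylsilyl)methyllithium C[Si](C)(C)C[Li]
Why: Acyl substitution of the ester by Me3SiCH2Li stops at the enolate of the α-silyl ketone (no over-addition), and methanolysis of the C–Si bond gives the methyl ketone.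

Step 11
Reactants: 18 1-[(4S,5R)-2,2,4-trimethyl-5-[(2E,4S)-4-methylhex-2-en-2-yl]-1,3-dioxolan-4-yl]ethanone; 10 (3aS,7aR,7Z)-7-(methoxymethylidene)-2,2,3a-trimethyl-4-oxo-3a,4,7,7a-tetrahydro-1,3-benzodioxol-6-yl trifluoromethanesulfonate
Product: 23 7,8:2',3'-di-O-isopropylidene derivative of the target, via lithium ketone enolate 19 (not isolated), via substitution adduct 20 (not isolated), via Z-oxatriene 21 (not isolated), via methoxypyran 22 (not isolated)
Conditions: 18, LiN(SiMe3)2 (2.1 equiv), THF, −78 °C; 10, −78 → 0 °C; AcOH; then PhMe, 70 °C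
Reagents that add atoms: none
Why: Addition–elimination of the methyl ketone enolate at C4a of the vinylogous acyl triflate (attack at C6=O is hindered by quaternary C7) forges C4–C4a, and the adduct then tautomerises to the 1-oxatriene, closes by thermal oxa-6π electrocyclisation to the 2-methoxy-2H-pyran and loses methanol by 1,4-elimination to give the pyran ring, with no stereocentre affected.

Step 12
Reactants: 23 7,8:2',3'-di-O-isopropylidene derivative of the target
Product: 24 target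
Conditions: TFA/H2O/THF (1:1:4), 0 °C → rt
Reagents that add atoms: none
Why: Acid-catalysed acetal hydrolysis removes both acetonides (the strained trans-fused one first) and frees the four hydroxyls without touching any stereocentre.

**Compound list**
1 | dimethyl (4S,5S)-2,2-dimethyl-1,3-dioxolane-4,5-dicarboxylate (dimethyl 2,3-O-isopropylidene-D-tartrate) | COC(=O)[C@H]1OC(C)(C)O[C@@H]1C(=O)OC | starting material
2 | lithium ester enolate of 1 (C4 trigonal, C5 still S) | [Li+].[O-]C(OC)=C1OC(C)(C)O[C@@H]1C(=O)OC | intermediate (not isolated)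
3 | dimethyl (4S,5S)-2,2,4-trimethyl-1,3-dioxolane-4,5-dicarboxylate | COC(=O)[C@@]1(C)OC(C)(C)O[C@@H]1C(=O)OC | intermediate
4 | methyl (4S,5S)-5-[methoxy(methyl)carbamoyl]-2,2,4-trimethyl-1,3-dioxolane-4-carboxylate | COC(=O)[C@@]1(C)OC(C)(C)O[C@@H]1C(=O)N(C)OC | intermediate
5 | methyl (4S,5S)-5-(methoxyacetyl)-2,2,4-trimethyl-1,3-dioxolane-4-carboxylate | COC(=O)[C@@]1(C)OC(C)(C)O[C@@H]1C(=O)COC | intermediate
6 | lithium (Z)-enolate of 5 (enolate O cis to OMe) | COC(=O)[C@@]1(C)OC(C)(C)O[C@@H]1/C([O-])=C/OC.[Li+] | intermediate (not isolated)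
7 | methyl (4S,5S)-5-[(Z)-2-methoxy-1-(trifluoromethylsulfonyloxy)ethenyl]-2,2,4-trimethyl-1,3-dioxolane-4-carboxylate | COC(=O)[C@@]1(C)OC(C)(C)O[C@@H]1/C(OS(=O)(=O)C(F)(F)F)=C/OC | intermediate
8 | methyl (4S,5R)-5-[(1Z)-1-methoxy-3-oxobut-1-en-2-yl]-2,2,4-trimethyl-1,3-dioxolane-4-carboxylate | COC(=O)[C@@]1(C)OC(C)(C)O[C@@H]1/C(C(C)=O)=C/OC | intermediate
9 | potassium enolate of (3aS,7aR,7Z)-7-(methoxymethylidene)-2,2,3a-trimethyl-7,7a-dihydro-1,3-benzodioxole-4,6(3aH,5H)-dione | O=C2[C@@]1(C)OC(C)(C)O[C@@H]1/C(=C/OC)C([O-])=C2.[K+] | intermediate (not isolated)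
10 | (3aS,7aR,7Z)-7-(methoxymethylidene)-2,2,3a-trimethyl-4-oxo-3a,4,7,7a-tetrahydro-1,3-benzodioxol-6-yl trifluoromethanesulfonate | O=C2[C@@]1(C)OC(C)(C)O[C@@H]1/C(=C/OC)C(OS(=O)(=O)C(F)(F)F)=C2 | intermediate
11 | (S)-1-bromo-2-methylbutane | CC[C@H](C)CBr | starting material
12 | [(2S)-2-methylbutyl]magnesium bromide | CC[C@H](C)C[Mg]Br | intermediate (not isolated)
13 | methyl (4S,5S)-2,2,4-trimethyl-5-[(3S)-3-methylpentanoyl]-1,3-dioxolane-4-carboxylate | COC(=O)[C@@]1(C)OC(C)(C)O[C@@H]1C(=O)C[C@@H](C)CC | intermediate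
14 | potassium (Z)-enolate of 13 (enolate O cis to the sec-butyl group) | COC(=O)[C@@]1(C)OC(C)(C)O[C@@H]1/C([O-])=C/[C@@H](C)CC.[K+] | intermediate (not isolated)
15 | methyl (4S,5S)-2,2,4-trimethyl-5-[(1Z,3S)-3-methyl-1-(trifluoromethylsulfonyloxy)pent-1-en-1-yl]-1,3-dioxolane-4-carboxylate | COC(=O)[C@@]1(C)OC(C)(C)O[C@@H]1/C(OS(=O)(=O)C(F)(F)F)=C/[C@@H](C)CC | intermediate
16 | methyl (4S,5R)-2,2,4-trimethyl-5-[(2E,4S)-4-methylhex-2-en-2-yl]-1,3-dioxolane-4-carboxylate | COC(=O)[C@@]1(C)OC(C)(C)O[C@@H]1/C(C)=C/[C@@H](C)CC | intermediate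
17 | lithium enolate of the α-trimethylsilyl ketone formed from 16 | C[Si](C)(C)C=C([O-])[C@@]1(C)OC(C)(C)O[C@@H]1/C(C)=C/[C@@H](C)CC.[Li+] | intermediate (not isolated)
18 | 1-[(4S,5R)-2,2,4-trimethyl-5-[(2E,4S)-4-methylhex-2-en-2-yl]-1,3-dioxolan-4-yl]ethanone | CC(=O)[C@@]1(C)OC(C)(C)O[C@@H]1/C(C)=C/[C@@H](C)CC | intermediate
19 | lithium enolate of 18 | C=C([O-])[C@@]1(C)OC(C)(C)O[C@@H]1/C(C)=C/[C@@H](C)CC.[Li+] | intermediate (not isolated)
20 | substitution adduct: the enone of 10 with CH2C(=O)–(side-chain dioxolane) on C4a in place of OTf | O=C2[C@@]1(C)OC(C)(C)O[C@@H]1/C(=C/OC)C(CC(=O)[C@@]3(C)OC(C)(C)O[C@@H]3/C(C)=C/[C@@H](C)CC)=C2 | intermediate (not isolated)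
21 | 1-oxatriene tautomer of 20 (C4=C4a exocyclic, C3=O cis to C8a, C5 as CH2) | O=C2[C@@]1(C)OC(C)(C)O[C@@H]1/C(=C/OC)/C(=C\C(=O)[C@@]3(C)OC(C)(C)O[C@@H]3/C(C)=C/[C@@H](C)CC)C2 | intermediate (not isolated)
22 | 1-methoxy-1H-isochromene (2-methoxy-2H-pyran) from ring closure of 21, C1 epimers | O=C2[C@@]1(C)OC(C)(C)O[C@@H]1C3=C(C2)C=C(OC3OC)[C@@]4(C)OC(C)(C)O[C@@H]4/C(C)=C/[C@@H](C)CC | intermediate (not isolated)
23 | 7,8:2',3'-di-O-isopropylidene derivative of the target (7S,8R,2'S,3'R,4'E,6'S) | O=C2[C@@]1(C)OC(C)(C)O[C@@H]1C3=COC(=CC3=C2)[C@@]4(C)OC(C)(C)O[C@@H]4/C(C)=C/[C@@H](C)CC | intermediate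
24 | (7S,8R)-3-[(2S,3R,4E,6S)-2,3-dihydroxy-4,6-dimethyloct-4-en-2-yl]-7,8-dihydroxy-7-methyl-7,8-dihydro-6H-isochromen-6-one | CC[C@H](C)/C=C(\C)[C@@H](O)[C@](C)(O)C1=CC2=CC(=O)[C@@](C)(O)[C@H](O)C2=CO1 | target

**Step count and risks**

Total steps: 12. Longest linear sequence: 8 steps (1, 2, 7, 8, 9, 10, 11, 12; the ring branch 1–6, 11, 12 is equally long).

The three steps most likely to fail:

Step 4 needs the base to take a CH2OMe proton and not the dioxolane C–H next to the ketone, whose removal would open the ring by β-elimination. If this selectivity is poor, the ketone of 5 is used as an electrophile instead. 1-Ethoxyvinyllithium (ethyl vinyl ether, t-BuLi, THF, −78 °C) adds to 5 to give the tertiary alcohol F1. Dilute aqueous oxalic acid unmasks the acetyl group to give the α-hydroxy ketone F2. Dehydration with the Burgess reagent (PhMe, 60 °C) towards the CH2OMe group gives 8; either alkene isomer serves, since that geometry is lost in step 11. This fallback sets out from 5 and comes back at 8, replacing steps 4 and 5.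

Step 6 can fail in the Dieckmann closure (hindered ester, strained trans-fused acetonide) or in the site of O-triflation. The fallback reverses the ring order and makes the pyran first. From 16, 1-propynyllithium/BF3·OEt2 (THF, −78 °C) gives the ynone F3. Copper-catalysed β-borylation (CuCl, NaOt-Bu, Xantphos, B2pin2, MeOH, THF) gives the (Z)-β-boryl enone F4. Suzuki coupling with 7 (Pd(dppf)Cl2, K3PO4, dioxane/H2O, 60 °C) gives the push–pull dienone F5. Warming F5 with PPTS in PhMe isomerises the C4=C4a bond, closes the 2-methoxy-2H-pyran F6 by oxa-6π electrocyclisation, and by loss of methanol gives the 4-methylene-4H-pyran F7. Its exocyclic carbon, the only nucleophilic site, then acylates on the neighbouring methyl ester (i-Pr2NEt, PhMe, 110 °C) to close the carbocycle and give 23. This last acylation is itself untested. The fallback sets out from 7 and 16 and comes back at 23.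

Step 11 can fail if the lithium enolate adds to the C6 carbonyl of 10 (followed by fragmentation) instead of substituting at C4a. The fallback brings C4 in as an alkyne under palladium catalysis. From 16, i-Bu2AlH (CH2Cl2, −78 °C) gives the aldehyde F8. The Ohira–Bestmann reagent (K2CO3, MeOH) gives the alkyne F9. Sonogashira coupling with 10 (Pd(PPh3)4, CuI, Et3N, THF, rt) gives the enynone F10. PPTS in wet acetone hydrolyses the enol ether to the hydroxymethylene ketone F11, whose enol oxygen adds 6-endo to the conjugated alkyne (AgOTf cat. if needed) to give 23. This fallback sets out from 16 and 10 and comes back at 23.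

**Further compounds**
F1 | step 4 | adduct of 1-ethoxyvinyllithium with the ketone of 5 (tertiary alcohol, new centre as a mixture; dioxolane 4S,5R unchanged in space) | COC(=O)[C@@]1(C)OC(C)(C)O[C@@H]1C(O)(COC)C(OCC)=C
F2 | step 4 | α-hydroxy methyl ketone from hydrolysis of F1 | COC(=O)[C@@]1(C)OC(C)(C)O[C@@H]1C(O)(COC)C(C)=O
F3 | step 6 | 1-[(4S,5R)-2,2,4-trimethyl-5-[(2E,4S)-4-methylhex-2-en-2-yl]-1,3-dioxolan-4-yl]but-2-yn-1-one | CC#CC(=O)[C@@]1(C)OC(C)(C)O[C@@H]1/C(C)=C/[C@@H](C)CC
F4 | step 6 | (Z)-β-(pinacolboryl) enone from F3 (boron trans to the carbonyl) | C/C(B2OC(C)(C)C(C)(C)O2)=C\C(=O)[C@@]1(C)OC(C)(C)O[C@@H]1/C(C)=C/[C@@H](C)CC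
F5 | step 6 | cross-conjugated dienone from Suzuki coupling of 7 with F4 (C4=C4a E, methyl ester still present) | COC(=O)[C@@]1(C)OC(C)(C)O[C@@H]1/C(=C/OC)/C(C)=C/C(=O)[C@@]2(C)OC(C)(C)O[C@@H]2/C(C)=C/[C@@H](C)CC
F6 | step 6 | 2-methoxy-4-methyl-2H-pyran from oxa-6π closure of F5 | COC(=O)[C@@]1(C)OC(C)(C)O[C@@H]1C2=C(C)C=C(OC2OC)[C@@]3(C)OC(C)(C)O[C@@H]3/C(C)=C/[C@@H](C)CC
F7 | step 6 | 4-methylene-4H-pyran from F6 by loss of methanol | COC(=O)[C@@]1(C)OC(C)(C)O[C@@H]1C2=COC(=CC2=C)[C@@]3(C)OC(C)(C)O[C@@H]3/C(C)=C/[C@@H](C)CC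
F8 | step 11 | (4S,5R)-2,2,4-trimethyl-5-[(2E,4S)-4-methylhex-2-en-2-yl]-1,3-dioxolane-4-carbaldehyde | O=C[C@@]1(C)OC(C)(C)O[C@@H]1/C(C)=C/[C@@H](C)CC
F9 | step 11 | terminal alkyne from F8 (ethynyl in place of formyl) | C#C[C@@]1(C)OC(C)(C)O[C@@H]1/C(C)=C/[C@@H](C)CC
F10 | step 11 | enynone from Sonogashira coupling of 10 with F9 | O=C2[C@@]1(C)OC(C)(C)O[C@@H]1/C(=C/OC)C(C#C[C@@]3(C)OC(C)(C)O[C@@H]3/C(C)=C/[C@@H](C)CC)=C2
F11 | step 11 | hydroxymethylene ketone from hydrolysis of the enol ether of F10 | O=C2[C@@]1(C)OC(C)(C)O[C@@H]1C(=CO)C(C#C[C@@]3(C)OC(C)(C)O[C@@H]3/C(C)=C/[C@@H](C)CC)=C2
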